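**Plan**

- Cuts, in pterocarpan numbering: O5–C6 (ether, reached through the C6 lactone); then O5–C6(=O) and C6a–C6b together, which leads back to a 3-diazoflavanone; then C11a–C11b (aryl to chromone C2). Ring F and the prenyl group are cut from ring D, ring E from ring A.
- Enabling feature: ring C with C6 attached to C6a is a chroman-4-one of ring D made one atom smaller. C6 is the former carbonyl carbon, C6a the former diazo carbon, and O5 of ring A sits where it closes a six-membered ring onto C6.
- Forward order: ring F and the C10 prenyl group go onto ring D (two Claisen rearrangements, cross-metathesis), then the pyranone ring. Ring E is made on ring A. The halves are joined by 1,4-addition, then diazo transfer, then rings C and B form in one photochemical step. Ring B is finally re-made at the CH2 level.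
- Stereochemistry: C11a comes from the chiral diene ligand on rhodium in the 1,4-addition. C6a comes from C11a, because the lactone enol can only be protonated to the cis-fused system.

Key step: step 13

Assumption: (R,R)-Ph-bod on monovalent rhodium is taken to deliver the aryl group to the chromone face that gives the 2R flavanone (the sense it shows with cyclohexenone); if the opposite sense is found, (S,S)-Ph-bod is used with nothing else changed.

Remark: no configuration changes after step 10; only the CIP descriptors change with the substituents (2R in 20 and 21, 2S in 22 and 23, 6aS,11aR in 25, 6aR,11aR in 26 and 27).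

**Route**

Step 1
Reactants: 1 2',4',5'-trihydroxyacetophenone; 2 allyl bromide
Product: 3 1-[4-(allyloxy)-2,5-dihydroxyphenyl]ethanone
Conditions: K2CO3 (1.05 equiv), DMF, 0 °C to rt, argon
Reagents that add atoms: none
Why: Williamson etherification in which the 4-OH, para to the acetyl group and therefore the most acidic, is alkylated while the chelated 2-OH and the less acidic 5-OH stay free.

Step 2
Reactants: 3 1-[4-(allyloxy)-2,5-dihydroxyphenyl]ethanone; 4 3-chloro-3-methylbut-1-yne
Product: 5 1-[4-(allyloxy)-2-hydroxy-5-(2-methylbut-3-yn-2-yloxy)phenyl]ethanone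
Conditions: DBU (1.3 equiv), CuCl2·2H2O (1 mol%), MeCN, 0 °C, argon
Reagents that add atoms: none
Why: Copper-catalysed propargylic etherification of a phenol, which should take the free 5-OH because the 2-OH is tied up in the hydrogen bond to the acetyl group.

Step 3
Reactants: 5 1-[4-(allyloxy)-2-hydroxy-5-(2-methylbut-3-yn-2-yloxy)phenyl]ethanone
Product: 7 1-(7-allyl-6,8-dihydroxy-2,2-dimethyl-2H-chromen-5-yl)ethanone, via chromene allyl ether 6 (not isolated)
Conditions: PhNEt2, 140 °C, then 200 °C, argon
Reagents that add atoms: none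
Why: Two aromatic Claisen rearrangements in sequence, the propargyl ether first (then 1,5-H shift and oxa-6π closure to ring F) and the allyl ether at the higher temperature, each having only one free ortho carbon, so both regiochemistries are fixed.

Step 4
Reactants: 7 1-(7-allyl-6,8-dihydroxy-2,2-dimethyl-2H-chromen-5-yl)ethanone; 8 2-methylbut-2-ene
Product: 9 1-[6,8-dihydroxy-2,2-dimethyl-7-(3-methylbut-2-enyl)-2H-chromen-5-yl]ethanone
Conditions: second-generation Grubbs catalyst RuCl2(=CHPh)(PCy3)(H2IMes) (5 mol%), 8/CH2Cl2 1:1, 40 °C, sealed tube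
Reagents that add atoms: none
Why: Olefin cross-metathesis turns the terminal allyl group into prenyl, a standard move on ortho-allylphenols, while the ring alkene of the chromene next to a quaternary carbon should not take part.

Step 5
Reactants: 9 1-[6,8-dihydroxy-2,2-dimethyl-7-(3-methylbut-2-enyl)-2H-chromen-5-yl]ethanone
Product: 10 1-[6-hydroxy-2,2-dimethyl-7-(3-methylbut-2-enyl)-8-(triisopropylsilyloxy)-2H-chromen-5-yl]ethanone
Conditions: TIPSOTf (1.05 equiv), 2,6-lutidine, CH2Cl2, −78 to 0 °C
Reagents that add atoms: triisopropylsilyl triflate, CC(C)[Si](OS(=O)(=O)C(F)(F)F)(C(C)C)C(C)C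
Why: Silylation of the 8-OH, para to the acetyl group and not chelated, leaves the hydrogen-bonded 6-OH free for the pyranone ring.

Step 6
Reactants: 10 1-[6-hydroxy-2,2-dimethyl-7-(3-methylbut-2-enyl)-8-(triisopropylsilyloxy)-2H-chromen-5-yl]ethanone; 11 N,N-dimethylformamide dimethyl acetal
Product: 13 8-(3-methylbut-2-enyl)-7-(triisopropylsilyloxy)chromen-4-one carrying the 2,2-dimethylpyran ring F across C5–C6 (pyran oxygen on C6), via enaminone 12 (not isolated)
Conditions: toluene, 100 °C; then AcOH, 80 °C
Reagents that add atoms: none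
Why: Enaminone formation at the methyl ketone followed by acid-mediated addition of the ortho phenol and loss of dimethylamine is the standard chromone synthesis from 2-hydroxyacetophenones.

Step 7
Reactants: 14 5-bromo-2,4-dihydroxybenzaldehyde
Product: 15 5-bromo-2-hydroxy-4-(triisopropylsilyloxy)benzaldehyde
Conditions: TIPSCl (1.1 equiv), imidazole (2.2 equiv), DMF, 0 °C to rt
Reagents that add atoms: triisopropylsilyl chloride, CC(C)[Si](Cl)(C(C)C)C(C)C
Why: Selective silylation of the acidic 4-OH, the 2-OH being held by the aldehyde hydrogen bond.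

Step 8
Reactants: 15 5-bromo-2-hydroxy-4-(triisopropylsilyloxy)benzaldehyde; 16 2-methylprop-1-enylmagnesium bromide
Product: 18 6-bromo-2,2-dimethyl-7-(triisopropylsilyloxy)-2H-chromene, via benzylic alcohol 17 (not isolated)
Conditions: 16 (2.5 equiv), THF, −78 to 0 °C; aq. NH4Cl; then PPTS (5 mol%), toluene, 60 °C
Reagents that add atoms: none
Why: Grignard 1,2-addition to the salicylaldehyde gives an ortho-hydroxybenzyl allylic alcohol that on mild acid loses water to a vinyl ortho-quinone methide and closes by oxa-6π electrocyclisation, so ring E can only form in the linear sense with bromine at C6.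

Step 9
Reactants: 18 6-bromo-2,2-dimethyl-7-(triisopropylsilyloxy)-2H-chromene
Product: 19 [2,2-dimethyl-7-(triisopropylsilyloxy)-2H-chromen-6-yl]boronic acid
Conditions: B(OiPr)3 (1.5 equiv), then n-BuLi (1.2 equiv), THF/toluene, −78 °C; 1 M HCl, 0 °C
Reagents that add atoms: triisopropyl borate, CC(C)OB(OC(C)C)OC(C)C; water, O
Why: Bromine–lithium exchange with the borate already present traps the aryllithium before the ortho O-to-C silyl shift can occur, which the bulky triisopropylsilyl group slows further.

Step 10
Reactants: 13 chromone of ring D and ring F; 19 [2,2-dimethyl-7-(triisopropylsilyloxy)-2H-chromen-6-yl]boronic acid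
Product: 20 (2R)-2-[2,2-dimethyl-7-(triisopropylsilyloxy)-2H-chromen-6-yl] derivative of the chroman-4-one corresponding to 13 (the 2R flavanone)
Conditions: [RhCl(C2H4)2]2 (3 mol%), (R,R)-Ph-bod (6.6 mol%), K3PO4 (0.5 equiv), 19 (3 equiv), dioxane/H2O 10:1, 40 °C
Reagents that add atoms: none
Why: Hayashi–Miyaura asymmetric 1,4-addition of an arylboronic acid to a chromone, in which the aryl–rhodium species bound to the chiral diene inserts the C2=C3 bond on one face and so sets C2 (the later C11a) as R.

Step 11
Reactants: 20 the 2R flavanone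
Product: 22 (2S)-3-diazo derivative of flavanone 20, via trifluoroacetyl ketone 21 (not isolated)
Conditions: LiN(SiMe3)2 (1.2 equiv), THF, −78 °C; CF3CO2CH2CF3 (1.5 equiv), −78 °C; then 4-acetamidobenzenesulfonyl azide (1.5 equiv), Et3N (1.5 equiv), H2O (1 equiv), MeCN, 0 °C to rt
Reagents that add atoms: 4-acetamidobenzenesulfonyl azide, CC(=O)Nc1ccc(cc1)S(=O)(=O)N=[N+]=[N-]
Why: Detrifluoroacetylative diazo transfer, the standard way to put a diazo group next to a simple ketone, with the enolate kept at −78 °C so that ring-opening at O1–C2 is avoided; once C3 carries the diazo group C2 can no longer epimerise.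

Step 12
Reactants: 22 the silylated (2S)-3-diazoflavanone
Product: 23 (2S)-3-diazo-7-hydroxy-2-(7-hydroxy-2,2-dimethyl-2H-chromen-6-yl)-8-(3-methylbut-2-enyl)chroman-4-one carrying ring F across C5–C6
Conditions: TBAF (2.5 equiv), AcOH (3.5 equiv), THF, 0 °C, dark; used at once
Reagents that add atoms: none
Why: Fluoride cleavage of both aryl silyl ethers, buffered with acetic acid so that no phenoxide builds up next to the benzylic C2–O1 bond, under conditions a cyclic aryl diazoketone tolerates.

Step 13
Reactants: 23 the (2S)-3-diazoflavanone with both phenols free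
Product: 25 (6aS,11aR)-9-hydroxy-10-(3-methylbut-2-enyl)pterocarpan-6-one carrying ring E across C2–C3 and ring F across C7–C8, via aryl alkyl ketene 24 (not isolated)
Conditions: hν (405 nm LED), degassed dry CH2Cl2 (0.005 M), 0 °C to rt, then rt in the dark
Reagents that add atoms: none
Why: Excitation of the s-cis-locked diazoketone expels N2 in concert with the 1,2-shift of ring D carbon C6b (flavanone C4a) from the carbonyl carbon (future C6) to the diazo carbon (future C6a), a photochemical Wolff rearrangement that contracts the pyranone to ring C and leaves C6 as an aryl alkyl ketene on C6a. The closest known reaction type is the photo-Wolff ring contraction of cyclic 2-diazoketones with capture of the ketene by an oxygen nucleophile. Ring C thus arises by ring contraction (six- to five-membered, aryl migration), and ring B closes by addition of the ring A phenol O5 to the sp carbon C6 with the C=O bond exocyclic (6-exo-dig), a six-membered lactonisation. The new stereocentre C6a is set when the resulting ester enol is protonated on the face syn to H-11a, the only face that leads to the low-energy cis B/C fusion, and because this α-carbon stays epimerisable the cis lactone is also the thermodynamic product, so C11a controls C6a. The step needs aryl migration to win over the carbene channels (1,2-shift of H-2 to the flavone, O–H insertion, aryl shift from C2) and intramolecular capture to win over intermolecular capture: the ring holds the diazoketone s-cis, direct irradiation without a metal avoids a free carbene or carbenoid, the migrating aryl carbon is electron-rich, 405 nm light should not be absorbed by the two chromenes, and high dilution in a dry non-nucleophilic solvent leaves O5 as the only nucleophile within reach.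

Step 14
Reactants: 25 the cis-lactone
Product: 26 cis-2-(7-hydroxy-2,2-dimethyl-2H-chromen-6-yl)-3-(hydroxymethyl)-2,3-dihydrobenzofuran of ring D (6aR,11aR in pterocarpan numbering; ring B opened between O5 and C6)
Conditions: LiAlH4 (4 equiv), THF, −20 to 0 °C; aq. potassium sodium tartrate (KNaC4H4O6)
Reagents that add atoms: none
Why: Hydride reduction of the aryl ester gives the primary alcohol and the ring A phenol fast enough that the intermediate aldehyde is reduced before C6a can enolise; this route is preferred to Lewis-acid silane reduction of the lactol, which would ionise the doubly oxygen-activated benzylic C11a–O11 bond.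

Step 15
Reactants: 26 the triol
Product: 27 Lespecyrtin E4
Conditions: PPh3 (1.5 equiv), DIAD (1.5 equiv), THF (0.01 M), 0 °C to rt
Reagents that add atoms: none
Why: Mitsunobu etherification closes ring B by 6-exo-tet attack of the O5 phenol on the activated primary carbon C6, touching no stereocentre, while the hindered O9 phenol cannot reach C6 and should stay free at high dilution.

**Compound list**

1 | 2',4',5'-trihydroxyacetophenone | CC(=O)c1cc(O)c(O)cc1O | starting material
2 | allyl bromide | C=CCBr | starting material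
3 | 1-[4-(allyloxy)-2,5-dihydroxyphenyl]ethanone | CC(=O)c1cc(O)c(OCC=C)cc1O | intermediate
4 | 3-chloro-3-methylbut-1-yne | CC(C)(Cl)C#C | starting material
5 | 1-[4-(allyloxy)-2-hydroxy-5-(2-methylbut-3-yn-2-yloxy)phenyl]ethanone | CC(=O)c1cc(OC(C)(C)C#C)c(OCC=C)cc1O | intermediate
6 | 1-[8-(allyloxy)-6-hydroxy-2,2-dimethyl-2H-chromen-5-yl]ethanone | CC(=O)c1c(O)cc(OCC=C)c2OC(C)(C)C=Cc12 | intermediate
7 | 1-(7-allyl-6,8-dihydroxy-2,2-dimethyl-2H-chromen-5-yl)ethanone | CC(=O)c1c(O)c(CC=C)c(O)c2OC(C)(C)C=Cc12 | intermediate
8 | 2-methylbut-2-ene | CC=C(C)C | starting material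
9 | 1-[6,8-dihydroxy-2,2-dimethyl-7-(3-methylbut-2-enyl)-2H-chromen-5-yl]ethanone | CC(=O)c1c(O)c(CC=C(C)C)c(O)c2OC(C)(C)C=Cc12 | intermediate
10 | 1-[6-hydroxy-2,2-dimethyl-7-(3-methylbut-2-enyl)-8-(triisopropylsilyloxy)-2H-chromen-5-yl]ethanone | CC(=O)c1c(O)c(CC=C(C)C)c(O[Si](C(C)C)(C(C)C)C(C)C)c2OC(C)(C)C=Cc12 | intermediate
11 | N,N-dimethylformamide dimethyl acetal | COC(OC)N(C)C | starting material
12 | (E)-3-(dimethylamino)-1-[6-hydroxy-2,2-dimethyl-7-(3-methylbut-2-enyl)-8-(triisopropylsilyloxy)-2H-chromen-5-yl]prop-2-en-1-one | CN(C)/C=C/C(=O)c1c(O)c(CC=C(C)C)c(O[Si](C(C)C)(C(C)C)C(C)C)c2OC(C)(C)C=Cc12 | intermediate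
13 | 8-(3-methylbut-2-enyl)-7-(triisopropylsilyloxy)chromen-4-one with 2,2-dimethylpyran ring F fused at C5–C6 (oxygen on C6) | O=C1C=COc2c(CC=C(C)C)c(O[Si](C(C)C)(C(C)C)C(C)C)c3OC(C)(C)C=Cc3c12 | intermediate
14 | 5-bromo-2,4-dihydroxybenzaldehyde | O=Cc1cc(Br)c(O)cc1O | starting material
15 | 5-bromo-2-hydroxy-4-(triisopropylsilyloxy)benzaldehyde | O=Cc1cc(Br)c(O[Si](C(C)C)(C(C)C)C(C)C)cc1O | intermediate
16 | 2-methylprop-1-enylmagnesium bromide | CC(C)=C[Mg]Br | starting material
17 | 4-bromo-2-(1-hydroxy-3-methylbut-2-enyl)-5-(triisopropylsilyloxy)phenol (racemic carbinol) | CC(C)=CC(O)c1cc(Br)c(O[Si](C(C)C)(C(C)C)C(C)C)cc1O | intermediate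
18 | 6-bromo-2,2-dimethyl-7-(triisopropylsilyloxy)-2H-chromene | CC1(C)C=Cc2cc(Br)c(O[Si](C(C)C)(C(C)C)C(C)C)cc2O1 | intermediate
19 | [2,2-dimethyl-7-(triisopropylsilyloxy)-2H-chromen-6-yl]boronic acid | CC1(C)C=Cc2cc(B(O)O)c(O[Si](C(C)C)(C(C)C)C(C)C)cc2O1 | intermediate
20 | (2R)-flavanone: chroman-4-one of 13 bearing the 2,2-dimethyl-7-(triisopropylsilyloxy)-2H-chromen-6-yl group at C2 | O=C1C[C@H](c2cc3C=CC(C)(C)Oc3cc2O[Si](C(C)C)(C(C)C)C(C)C)Oc2c(CC=C(C)C)c(O[Si](C(C)C)(C(C)C)C(C)C)c3OC(C)(C)C=Cc3c12 | intermediate
21 | (2R)-3-(trifluoroacetyl) derivative of 20 (C3 not defined, mainly enol) | O=C1C(C(=O)C(F)(F)F)[C@H](c2cc3C=CC(C)(C)Oc3cc2O[Si](C(C)C)(C(C)C)C(C)C)Oc2c(CC=C(C)C)c(O[Si](C(C)C)(C(C)C)C(C)C)c3OC(C)(C)C=Cc3c12 | intermediate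
22 | (2S)-3-diazo derivative of 20, both phenols silylated | [N-]=[N+]=C1C(=O)c2c3C=CC(C)(C)Oc3c(O[Si](C(C)C)(C(C)C)C(C)C)c(CC=C(C)C)c2O[C@H]1c1cc2C=CC(C)(C)Oc2cc1O[Si](C(C)C)(C(C)C)C(C)C | intermediate
23 | (2S)-3-diazo-7-hydroxy-2-(7-hydroxy-2,2-dimethyl-2H-chromen-6-yl)-8-(3-methylbut-2-enyl)chroman-4-one with ring F fused at C5–C6 | [N-]=[N+]=C1C(=O)c2c3C=CC(C)(C)Oc3c(O)c(CC=C(C)C)c2O[C@H]1c1cc2C=CC(C)(C)Oc2cc1O | intermediate
24 | ketene on C3 of the ring-contracted 2-aryl-2,3-dihydrobenzofuran (C2 configuration unchanged) | O=C=C1c2c3C=CC(C)(C)Oc3c(O)c(CC=C(C)C)c2O[C@H]1c1cc2C=CC(C)(C)Oc2cc1O | intermediate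
25 | (6aS,11aR)-cis-pterocarpan-6-one, the 6-oxo derivative of the target | CC(C)=CCc1c(O)c2c(c3c1O[C@H]1c4cc5c(cc4OC(=O)[C@@H]31)OC(C)(C)C=C5)C=CC(C)(C)O2 | intermediate
26 | cis-2-(7-hydroxy-2,2-dimethyl-2H-chromen-6-yl)-3-(hydroxymethyl)-2,3-dihydrobenzofuran of ring D, (6aR,11aR) in pterocarpan numbering | CC(C)=CCc1c(O)c2c(c3c1O[C@@H](c1cc4c(cc1O)OC(C)(C)C=C4)[C@H]3CO)C=CC(C)(C)O2 | intermediate
27 | Lespecyrtin E4, (6aR,11aR) | CC(C)=CCc1c(O)c2c(c3c1O[C@H]1c4cc5c(cc4OC[C@@H]31)OC(C)(C)C=C5)C=CC(C)(C)O2 | target

**Step count and risks**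

Total: 15 steps. Longest linear sequence: 12 steps (steps 1–6 and 10–15, from 1); the ring A branch is steps 7–9.

Steps most likely to fail:

1. Step 13. Nitrogen loss may run through a carbene channel (hydride shift to the flavone, O–H insertion by a phenol) instead of aryl migration, or capture of the ketene by O5 may be slow. The fallback sets out from 22 and comes back at 26. Irradiation of the bis-silyl ether 22 at 405 nm in CH2Cl2/MeOH keeps both phenols masked and lets methanol capture the ketene. Protonation of the ester enol on the face away from the C2 aryl group should give methyl cis-2-aryl-2,3-dihydrobenzofuran-3-carboxylate F1. LiAlH4 should reduce this to the bis-silylated primary alcohol F2, and TBAF/AcOH then gives 26. Ring B is then closed only by the Mitsunobu reaction of step 15.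

2. Step 10. Transmetalation and insertion of the ortho-silyloxy, electron-rich arylboronic acid may be slow, with protodeboronation taking over, or facial selectivity may be insufficient. The fallback sets out from 18 and 10 and comes back at 20. Bromine–lithium exchange of 18 (n-BuLi, −78 °C) and quenching with DMF gives 2,2-dimethyl-7-(triisopropylsilyloxy)-2H-chromene-6-carbaldehyde F3. Condensation of F3 with acetophenone 10 under pyrrolidine catalysis (Kabbe-type aldol condensation and oxa-Michael closure, so the O1–C2 bond is made instead of the C2–aryl bond) gives the racemic flavanone F4. Preparative chromatography on a chiral stationary phase then delivers 20.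

3. Step 11. The C3 enolate may open the ring by β-elimination of the O1 phenoxide (retro-oxa-Michael), which would erode the configuration at C2, or the amine-mediated transfer stage may do the same. The fallback sets out from 20 and comes back at 22. Aminomethylenation of 20 with tert-butoxybis(dimethylamino)methane in toluene at 60 °C, with no metal enolate, gives the 3-(dimethylaminomethylidene)flavanone F5. Treatment of F5 with tosyl azide in CH2Cl2 at rt (cycloaddition and fragmentation, the known diazo transfer to enaminones) then gives 22.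

**Further compounds**

F1 | step 13 | methyl cis-2-[2,2-dimethyl-7-(triisopropylsilyloxy)-2H-chromen-6-yl]-2,3-dihydrobenzofuran-3-carboxylate of ring D (9-O-silylated, ring F and prenyl in place) | CC(C)=CCc1c(O[Si](C(C)C)(C(C)C)C(C)C)c2c(c3c1O[C@@H](c1cc4c(cc1O[Si](C(C)C)(C(C)C)C(C)C)OC(C)(C)C=C4)[C@H]3C(=O)OC)C=CC(C)(C)O2
F2 | step 13 | bis-silyl ether of triol 26 | CC(C)=CCc1c(O[Si](C(C)C)(C(C)C)C(C)C)c2c(c3c1O[C@@H](c1cc4c(cc1O[Si](C(C)C)(C(C)C)C(C)C)OC(C)(C)C=C4)[C@H]3CO)C=CC(C)(C)O2
F3 | step 10 | 2,2-dimethyl-7-(triisopropylsilyloxy)-2H-chromene-6-carbaldehyde | O=Cc1cc2C=CC(C)(C)Oc2cc1O[Si](C(C)C)(C(C)C)C(C)C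
F4 | step 10 | racemic flavanone (20 and its enantiomer) | O=C1CC(c2cc3C=CC(C)(C)Oc3cc2O[Si](C(C)C)(C(C)C)C(C)C)Oc2c(CC=C(C)C)c(O[Si](C(C)C)(C(C)C)C(C)C)c3OC(C)(C)C=Cc3c12
F5 | step 11 | 3-(dimethylaminomethylidene) derivative of flavanone 20 (2S by CIP, same spatial arrangement) | CN(C)C=C1C(=O)c2c3C=CC(C)(C)Oc3c(O[Si](C(C)C)(C(C)C)C(C)C)c(CC=C(C)C)c2O[C@H]1c1cc2C=CC(C)(C)Oc2cc1O[Si](C(C)C)(C(C)C)C(C)C
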